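Retrosynthesis cuts, in order: the C8 ester; the C3–O–C10 furanone bridge (back to a C3 ynone and a C9,C10-diol); C11=C13; the C6–O lactone bond; then the C1≡C2/C6=O pair is folded back into the C1–C6 σ-bond of a ring-fusion epoxy ketone; ring A is re-aromatised; ring B is cut at C9–C10 and C7–C8.
Enabling feature: C1 and C6 are 1,6-related across the ten-membered ring, so C2–C3–C4–C5 (C3 oxygen, C4 methyl, cis C4=C5) are four adjacent carbons of a 2-methoxyphenol ring A fused through C1–C6 to a cyclohexane ring B (C1, C6–C10) that carries the sp3 stereocentres C7–C10.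
Forward order: arene 7 → C7–C8 bond (amine-catalysed Michael addition) → ring B by C9–C10 pinacol closure → dearomatisation of ring A and C1–C6 epoxidation → scission of C1–C6 opens the bicycle to the ten-membered ring → C6–O lactone → C11 methylene → furanone → C8 methacrylate.
Stereochemistry: C7 and C8 from the organocatalyst (syn adduct); C9 and C10 from the samarium pinacol (cis-diol anti to the C8 ether); C6 from hydride delivery anti to the C7 side chain; the Z C4=C5 bond from the arene.
Key step: step 16

Remark (numbering): atoms carry the germacrane numbers of the target in every intermediate: C1 ketone, C2=C3, ring oxygen between C3 and C10, C4=C5 (methyl C15 on C4), C6 lactone carbinol, C7 bearing C11 (C13 methylene, C12 carbonyl), C8 ester carbinol, C9 free carbinol, C10 quaternary (methyl C14); the target is (6S,7S,8S,9R,10R).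
Remark (faces): C9–O and C10–O lie on one face of ring B (the upper face); the C7 side chain, C8–O and later C6–O lie on the other; CIP letters change along the route, so the SMILES strings carry the absolute configuration.
Remark (oxirane): a ring-fusion oxirane must be cis to both six-membered rings; in 19 it is drawn on the upper face, and the other face would serve equally because both oxirane carbons lose their stereochemistry in step 16.
Assumption: 2-[(4-methoxybenzyl)oxy]acetaldehyde, dimethyl malonate, methacrylic anhydride and all reagents are taken as commercial.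

Step 1
Reactants: 1 3-methylcatechol
Product: 2 2-hydroxy-3-methylphenyl 4-methylbenzenesulfonate
Conditions: TsCl (1.0 equiv), Et3N, CH2Cl2, −20 to 0 °C
Reagents that add atoms: p-toluenesulfonyl chloride, Cc1ccc(cc1)S(Cl)(=O)=O
Why: Selective O-sulfonylation, in which the hydroxyl remote from the methyl group is the less hindered and should react first, and the sulfonate then deactivates the ring for step 3.

Step 2
Reactants: 2 2-hydroxy-3-methylphenyl 4-methylbenzenesulfonate
Product: 3 2-methoxy-3-methylphenyl 4-methylbenzenesulfonate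
Conditions: MeI, K2CO3, acetone, reflux
Reagents that add atoms: iodomethane, CI
Why: Williamson etherification of the remaining hindered phenoxide, under carbonate conditions that should not move the aryl sulfonate.

Step 3
Reactants: 3 2-methoxy-3-methylphenyl 4-methylbenzenesulfonate
Product: 4 5-formyl-2-methoxy-3-methylphenyl 4-methylbenzenesulfonate
Conditions: Cl2CHOMe, TiCl4, CH2Cl2, 0 °C; then H2O
Reagents that add atoms: dichloromethyl methyl ether, COC(Cl)Cl; water, O
Why: Rieche formylation (electrophilic aromatic substitution), in which the methoxy group directs the formyl carbon (the future C7) to its para position C6 because the sulfonate oxygen is switched off.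

Step 4
Reactants: 4 5-formyl-2-methoxy-3-methylphenyl 4-methylbenzenesulfonate
Product: 5 3-hydroxy-4-methoxy-5-methylbenzaldehyde
Conditions: KOH, MeOH/H2O, 65 °C; then aq. HCl
Reagents that add atoms: none
Why: Alkaline hydrolysis of the aryl sulfonate (attack at sulfur) frees the C2 phenol, and the non-enolisable, electron-rich aldehyde should tolerate hydroxide.

Step 5
Reactants: 5 3-hydroxy-4-methoxy-5-methylbenzaldehyde
Product: 6 2-bromo-3-hydroxy-4-methoxy-5-methylbenzaldehyde
Conditions: Br2, NaOAc, AcOH, 20 °C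
Reagents that add atoms: bromine, BrBr
Why: Electrophilic aromatic bromination directed by the free phenol to its only open ortho position C1 (between hydroxyl and formyl, as in the bromination of isovanillin), the para position being flanked by methyl and formyl.

Step 6
Reactants: 6 2-bromo-3-hydroxy-4-methoxy-5-methylbenzaldehyde
Product: 7 3-(benzyloxy)-2-bromo-4-methoxy-5-methylbenzaldehyde
Conditions: BnBr, K2CO3, DMF, 20 °C
Reagents that add atoms: benzyl bromide, BrCc1ccccc1
Why: Williamson benzylation masks the phenol so that no ortho-quinone methide can later form from the C10 benzylic ether.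

Step 7
Reactants: 7 3-(benzyloxy)-2-bromo-4-methoxy-5-methylbenzaldehyde; 8 dimethyl malonate
Product: 9 dimethyl 2-{[3-(benzyloxy)-2-bromo-4-methoxy-5-methylphenyl]methylidene}propanedioate
Conditions: piperidine (cat.), AcOH (cat.), toluene, reflux (Dean–Stark)
Reagents that add atoms: none
Why: Knoevenagel condensation turns C7 into a non-enolisable acceptor carbon that already carries C11 and C12.

Step 8
Reactants: 9 dimethyl 2-{[3-(benzyloxy)-2-bromo-4-methoxy-5-methylphenyl]methylidene}propanedioate; 10 2-[(4-methoxybenzyl)oxy]acetaldehyde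
Product: 11 dimethyl 2-{(1S,2S)-1-[3-(benzyloxy)-2-bromo-4-methoxy-5-methylphenyl]-2-[(4-methoxybenzyl)oxy]-3-oxopropyl}propanedioate
Conditions: (R)-α,α-diphenylprolinol trimethylsilyl ether (20 mol%), PhCO2H (20 mol%), toluene, 0 to 20 °C
Reagents that add atoms: none
Why: Amine-catalysed asymmetric Michael addition of an aldehyde to an alkylidene malonate, in which the E-enamine of 10, shielded on one face by the diphenyl(silyloxy)methyl group, adds through a synclinal open transition state and should set C8 (S) and C7 (S) in the syn relationship.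

Step 9
Reactants: 11 dimethyl 2-{(1S,2S)-1-[3-(benzyloxy)-2-bromo-4-methoxy-5-methylphenyl]-2-[(4-methoxybenzyl)oxy]-3-oxopropyl}propanedioate
Product: 13 dimethyl 2-{(1S,2S)-1-[2-acetyl-3-(benzyloxy)-4-methoxy-5-methylphenyl]-2-[(4-methoxybenzyl)oxy]-3-oxopropyl}propanedioate, via 1-ethoxyvinyl arene 12 (not isolated)
Conditions: Bu3Sn–C(OEt)=CH2, Pd(PPh3)4 (5 mol%), toluene, 100 °C; then 1 M HCl, THF, 20 °C
Reagents that add atoms: tributyl(1-ethoxyvinyl)stannane, CCCC[Sn](CCCC)(CCCC)C(=C)OCC; water, O
Why: Stille coupling of the aryl bromide followed by mild acid hydrolysis of the enol ether installs the C10 acetyl group (C10 and C14) without base, so neither the malonate nor the α-alkoxy aldehyde is enolised.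

Step 10
Reactants: 13 dimethyl 2-{(1S,2S)-1-[2-acetyl-3-(benzyloxy)-4-methoxy-5-methylphenyl]-2-[(4-methoxybenzyl)oxy]-3-oxopropyl}propanedioate
Product: 14 dimethyl 2-[(1S,2S,3R,4S)-5-(benzyloxy)-3,4-dihydroxy-6-methoxy-2-[(4-methoxybenzyl)oxy]-4,7-dimethyl-1,2,3,4-tetrahydronaphthalen-1-yl]propanedioate
Conditions: SmI2 (2.5 equiv), t-BuOH, THF, −78 to 20 °C
Reagents that add atoms: none
Why: Samarium diiodide pinacol coupling of the keto aldehyde closes ring B at C9–C10 through a samarium-bridged bis-alkoxide that enforces the cis-diol, and the C9 carbinol should form anti to the neighbouring C8 ether, which fixes C9 and C10.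

Step 11
Reactants: 14 ring B diol
Product: 15 C9,C10-acetonide of 14
Conditions: Me2C(OMe)2, PPTS (cat.), CH2Cl2, 20 °C
Reagents that add atoms: 2,2-dimethoxypropane, COC(C)(C)OC
Why: Acetal exchange with the cis-diol gives the cis-fused dioxolane, which blocks retro-aldol and elimination pathways of the tertiary benzylic C10 alcohol.

Step 12
Reactants: 15 C9,C10-acetonide malonate
Product: 16 acetonide methyl ester (C7 side chain CH2CO2Me)
Conditions: LiCl, H2O, DMSO, 140 °C
Reagents that add atoms: none
Why: Krapcho dealkoxycarbonylation (chloride demethylation, loss of CO2, protonation) trims the malonate to the C11–C12 acetate arm under neutral conditions.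

Step 13
Reactants: 16 acetonide methyl ester
Product: 17 tetralin phenol (free C2 hydroxyl)
Conditions: H2 (1 atm), Raney Ni, EtOH, 20 °C
Reagents that add atoms: none
Why: Hydrogenolysis over Raney Ni cleaves the phenolic benzyl ether, while alkyl p-methoxybenzyl ethers are known to survive this catalyst.

Step 14
Reactants: 17 tetralin phenol
Product: 18 ortho-quinone monoketal dienone (C2 ketone; C3 dimethyl ketal)
Conditions: PhI(OAc)2, MeOH, 0 °C
Reagents that add atoms: methanol, CO
Why: Oxidative dearomatisation of a 2-methoxyphenol by the hypervalent iodine reagent, in which methanol adds at the methoxy-bearing C3, and the C4 methyl group and full substitution at C1 and C6 should protect the dienone from Diels–Alder dimerisation.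

Step 15
Reactants: 18 ortho-quinone monoketal dienone
Product: 19 ring-fusion C1–C6 epoxy ketone (oxirane on the upper face)
Conditions: t-BuOOH (in decane), DBU, CH2Cl2, 0 to 20 °C
Reagents that add atoms: tert-butyl hydroperoxide, CC(C)(C)OO
Why: Weitz–Scheffer nucleophilic epoxidation, in which the hydroperoxide anion adds to C6 (β-carbon of the C2 enone) anti to the C7 side chain and the enolate closes on oxygen at C1, leaving the distal C4=C5 bond that electrophilic oxidants would prefer.

Step 16
Reactants: 19 ring-fusion C1–C6 epoxy ketone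
Product: 21 ten-membered (Z)-enone ynone ketal (C1≡C2; C3 dimethyl ketal; Z C4=C5; C6 ketone), via tosylhydrazone 20 (not isolated)
Conditions: TsNHNH2 (1.2 equiv), AcOH/CH2Cl2 (1:1), −20 to 20 °C
Reagents that add atoms: none
Why: Eschenmoser–Tanabe fragmentation: the sulfonyl hydrazide condenses with the C2 ketone (the only ketone, inductively activated by the flanking ketal and oxirane), and the hydrazone then opens the oxirane at C1 to an azoalkene C6-alkoxide. Collapse of the alkoxide to the C6 carbonyl breaks the C1–C6 σ-bond, forms C1≡C2 and expels N2 and p-toluenesulfinate; the closest known reaction is the fragmentation of the ring-fusion epoxy ketone of a bicyclo[4.4.0]decenone to cyclodec-5-ynone. No ring is closed by bond formation, since the ten-membered ring is unveiled by scission of the bond shared by rings A and B, so no cyclisation mode has to be met. No stereocentre is created: C7–C10 are spectators, both oxirane carbons become sp or sp2, and the Z C4=C5 bond is inherited from ring A. The selectivity needed is cleavage of C1–C6 and not C1–C10, which the substrate secures because the oxirane oxygen sits on C6 and the ring holds C1–C6 trans to the departing C2–N bond across C1=C2; the cold acetic acid medium should leave ketal, acetonide and ester intact.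

Step 17
Reactants: 21 ten-membered (Z)-enone ynone ketal
Product: 23 cis-fused 6,12-γ-lactone (ketal; acetonide; C8 p-methoxybenzyl ether), via hydroxy ester 22 (not isolated)
Conditions: LiBH(s-Bu)3, THF, −78 to 20 °C; then aq. NH4Cl
Reagents that add atoms: none
Why: 1,2-Reduction of the β,β-disubstituted enone by the bulky borohydride from the face anti to the C7 side chain and the C8 ether should give the C6 alkoxide cis to the acetate arm, which lactonises in the flask (intramolecular transesterification) to the cis-fused γ-lactone.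

Step 18
Reactants: 23 cis-fused 6,12-γ-lactone
Product: 24 C11 dimethylaminomethyl lactone (C11 epimers)
Conditions: LiN(SiMe3)2, THF, −78 °C; then Me2N=CH2+ I−, −78 to 0 °C
Reagents that add atoms: dimethylmethyleneiminium iodide, C=[N+](C)C.[I-]
Why: Mannich reaction of the lithium lactone enolate with the preformed iminium salt aminomethylates C11, and either C11 epimer serves.

Step 19
Reactants: 24 C11 dimethylaminomethyl lactone
Product: 26 α-methylene lactone (ketal; acetonide), via ammonium iodide 25 (not isolated)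
Conditions: MeI, MeOH, 20 °C; then aq. NaHCO3, CH2Cl2, 20 °C
Reagents that add atoms: none
Why: N-Methylation and Hofmann-type β-elimination of the quaternary ammonium salt unveil the C11=C13 exo-methylene group.

Step 20
Reactants: 26 α-methylene lactone
Product: 27 dihydroxy ynone (C3 ketone; C9 and C10 hydroxyls)
Conditions: AcOH/H2O/THF (3:1:1), 40 °C
Reagents that add atoms: water, O
Why: Aqueous acid hydrolysis of the allylic-propargylic dimethyl ketal and of the acetonide releases the C3 ynone and the diol, while the p-methoxybenzyl ether and the lactone are stable to dilute acetic acid.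

Step 21
Reactants: 27 dihydroxy ynone
Product: 28 C9 tert-butyldimethylsilyl ether
Conditions: TBSCl, imidazole, DMF, 0 to 20 °C
Reagents that add atoms: tert-butyldimethylsilyl chloride, CC(C)(C)[Si](C)(C)Cl
Why: Silylation with the chlorosilane and imidazole is selective for the secondary C9 hydroxyl over the tertiary propargylic C10 hydroxyl, so only C10–OH can later close onto C3.

Step 22
Reactants: 28 C9 tert-butyldimethylsilyl ether
Product: 30 furanone (C3–O–C10 bridge; C1 ketone; C2=C3), via β-diketone 29 (not isolated)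
Conditions: (Ph3P)AuCl (5 mol%), AgOTf (5 mol%), H2O (2 equiv), toluene, 20 °C
Reagents that add atoms: water, O
Why: Gold-catalysed cycloisomerisation of a γ-hydroxy ynone to a 3(2H)-furanone, in which π-activation directs water to C1 (β to the C3 carbonyl) and the C10 hydroxyl then adds to C3 with loss of water (5-exo-trig hemiketalisation and dehydration), leaving C10 unchanged.

Step 23
Reactants: 30 furanone
Product: 31 C8 alcohol
Conditions: DDQ, CH2Cl2/pH 7 buffer, 0 to 20 °C
Reagents that add atoms: none
Why: Oxidative cleavage of the p-methoxybenzyl ether by DDQ (hydride abstraction then hydrolysis) frees the C8 hydroxyl without touching the silyl ether, the lactone or the furanone.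

Step 24
Reactants: 31 C8 alcohol; 32 methacrylic anhydride
Product: 33 C8 methacrylate C9 silyl ether
Conditions: Et3N, DMAP (cat.), CH2Cl2, 0 to 20 °C
Reagents that add atoms: none
Why: DMAP-catalysed acylation of the only free hydroxyl (C8) with the anhydride installs the methacrylate.

Step 25
Reactants: 33 C8 methacrylate C9 silyl ether
Product: 34 CNP0252578.4
Conditions: HF·pyridine, THF/pyridine, 0 to 20 °C
Reagents that add atoms: none
Why: Fluoride-mediated desilylation under weakly acidic conditions frees the C9 hydroxyl and should avoid acyl migration and conjugate addition to the methylene lactone.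

Compound list
1 | 3-methylcatechol | Cc1cccc(O)c1O | starting material
2 | 2-hydroxy-3-methylphenyl 4-methylbenzenesulfonate | Cc1ccc(cc1)S(=O)(=O)Oc1cccc(C)c1O | intermediate
3 | 2-methoxy-3-methylphenyl 4-methylbenzenesulfonate | COc1c(C)cccc1OS(=O)(=O)c1ccc(C)cc1 | intermediate
4 | 5-formyl-2-methoxy-3-methylphenyl 4-methylbenzenesulfonate | COc1c(C)cc(C=O)cc1OS(=O)(=O)c1ccc(C)cc1 | intermediate
5 | 3-hydroxy-4-methoxy-5-methylbenzaldehyde | COc1c(C)cc(C=O)cc1O | intermediate
6 | 2-bromo-3-hydroxy-4-methoxy-5-methylbenzaldehyde | COc1c(C)cc(C=O)c(Br)c1O | intermediate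
7 | 3-(benzyloxy)-2-bromo-4-methoxy-5-methylbenzaldehyde (C1 Br, C2 OBn, C3 OMe, C4 Me, C6 CHO) | COc1c(C)cc(C=O)c(Br)c1OCc1ccccc1 | intermediate
8 | dimethyl malonate | COC(=O)CC(=O)OC | starting material
9 | dimethyl 2-{[3-(benzyloxy)-2-bromo-4-methoxy-5-methylphenyl]methylidene}propanedioate | COC(=O)C(=Cc1cc(C)c(OC)c(OCc2ccccc2)c1Br)C(=O)OC | intermediate
10 | 2-[(4-methoxybenzyl)oxy]acetaldehyde | O=CCOCc1ccc(OC)cc1 | starting material
11 | dimethyl 2-{(1S,2S)-1-[3-(benzyloxy)-2-bromo-4-methoxy-5-methylphenyl]-2-[(4-methoxybenzyl)oxy]-3-oxopropyl}propanedioate (syn adduct; C7 S, C8 S) | COc1c(C)cc(c(Br)c1OCc1ccccc1)[C@@H]([C@H](OCc1ccc(OC)cc1)C=O)C(C(=O)OC)C(=O)OC | intermediate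
12 | 1-ethoxyvinyl arene (11 with C(OEt)=CH2 in place of Br at C1) | COc1c(C)cc(c(C(=C)OCC)c1OCc1ccccc1)[C@@H]([C@H](OCc1ccc(OC)cc1)C=O)C(C(=O)OC)C(=O)OC | intermediate (not isolated)
13 | dimethyl 2-{(1S,2S)-1-[2-acetyl-3-(benzyloxy)-4-methoxy-5-methylphenyl]-2-[(4-methoxybenzyl)oxy]-3-oxopropyl}propanedioate | COc1c(C)cc(c(C(C)=O)c1OCc1ccccc1)[C@@H]([C@H](OCc1ccc(OC)cc1)C=O)C(C(=O)OC)C(=O)OC | intermediate
14 | dimethyl 2-[(1S,2S,3R,4S)-5-(benzyloxy)-3,4-dihydroxy-6-methoxy-2-[(4-methoxybenzyl)oxy]-4,7-dimethyl-1,2,3,4-tetrahydronaphthalen-1-yl]propanedioate (C9–OH and C10–OH cis, trans to C8–O; C7 arm cis to C8–O) | COc1c(C)cc2c(c1OCc1ccccc1)[C@](C)(O)[C@H](O)[C@@H](OCc1ccc(OC)cc1)[C@H]2C(C(=O)OC)C(=O)OC | intermediate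
15 | C9,C10-O-isopropylidene derivative of 14 (cis-fused dioxolane) | COc1c(C)cc2c(c1OCc1ccccc1)[C@]1(C)OC(C)(C)O[C@@H]1[C@@H](OCc1ccc(OC)cc1)[C@H]2C(C(=O)OC)C(=O)OC | intermediate
16 | acetonide methyl ester (15 with the C7 side chain trimmed to CH2CO2Me) | COc1c(C)cc2c(c1OCc1ccccc1)[C@]1(C)OC(C)(C)O[C@@H]1[C@@H](OCc1ccc(OC)cc1)[C@H]2CC(=O)OC | intermediate
17 | tetralin phenol (16 with free C2–OH) | COc1c(C)cc2c(c1O)[C@]1(C)OC(C)(C)O[C@@H]1[C@@H](OCc1ccc(OC)cc1)[C@H]2CC(=O)OC | intermediate
18 | ortho-quinone monoketal dienone (C2 ketone, C3 dimethyl ketal, C1=C6 and C4=C5; ring B as in 17) | COC1(OC)C(C)=CC2=C(C1=O)[C@]1(C)OC(C)(C)O[C@@H]1[C@@H](OCc1ccc(OC)cc1)[C@H]2CC(=O)OC | intermediate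
19 | ring-fusion C1–C6 epoxy ketone (oxirane on the upper face, C2 ketone, C3 dimethyl ketal, C4=C5) | COC1(OC)C(C)=C[C@@]23O[C@]2(C1=O)[C@]2(C)OC(C)(C)O[C@@H]2[C@@H](OCc4ccc(OC)cc4)[C@H]3CC(=O)OC | intermediate
20 | C2 p-toluenesulfonylhydrazone of 19 | COC1(OC)C(C)=C[C@@]23O[C@]2(C1=NNS(=O)(=O)c1ccc(C)cc1)[C@]2(C)OC(C)(C)O[C@@H]2[C@@H](OCc4ccc(OC)cc4)[C@H]3CC(=O)OC | intermediate (not isolated)
21 | ten-membered (Z)-enone ynone ketal (C1≡C2, C3 dimethyl ketal, Z C4=C5, C6 ketone, C7 CH2CO2Me, C8 OPMB, C9,C10 acetonide) | O=C1/C=C(/C)C(OC)(OC)C#C[C@]2(C)OC(C)(C)O[C@@H]2[C@@H](OCc2ccc(OC)cc2)[C@H]1CC(=O)OC | intermediate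
22 | C6 allylic alcohol of 21 (C6–OH cis to the C7 acetate arm) | O[C@H]1/C=C(/C)C(OC)(OC)C#C[C@]2(C)OC(C)(C)O[C@@H]2[C@@H](OCc2ccc(OC)cc2)[C@H]1CC(=O)OC | intermediate (not isolated)
23 | cis-fused 6,12-γ-lactone (ketal, alkyne, acetonide, C8 OPMB) | O=C1C[C@H]2[C@@H](O1)/C=C(/C)C(OC)(OC)C#C[C@]1(C)OC(C)(C)O[C@@H]1[C@H]2OCc1ccc(OC)cc1 | intermediate
24 | C11 dimethylaminomethyl lactone (C11 epimers) | CN(C)CC1C(=O)O[C@H]2/C=C(/C)C(OC)(OC)C#C[C@]3(C)OC(C)(C)O[C@@H]3[C@@H](OCc3ccc(OC)cc3)[C@@H]12 | intermediate
25 | trimethylammonium iodide of 24 | C[N+](C)(C)CC1C(=O)O[C@H]2/C=C(/C)C(OC)(OC)C#C[C@]3(C)OC(C)(C)O[C@@H]3[C@@H](OCc3ccc(OC)cc3)[C@@H]12.[I-] | intermediate (not isolated)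
26 | α-methylene lactone (C11=C13; ketal, acetonide, C8 OPMB) | C=C1C(=O)O[C@H]2/C=C(/C)C(OC)(OC)C#C[C@]3(C)OC(C)(C)O[C@@H]3[C@@H](OCc3ccc(OC)cc3)[C@@H]12 | intermediate
27 | dihydroxy ynone (C3 ketone, C1≡C2, C9–OH, C10–OH) | C=C1C(=O)O[C@H]2/C=C(/C)C(=O)C#C[C@](C)(O)[C@H](O)[C@@H](OCc3ccc(OC)cc3)[C@@H]12 | intermediate
28 | C9 tert-butyldimethylsilyl ether of 27 | C=C1C(=O)O[C@H]2/C=C(/C)C(=O)C#C[C@](C)(O)[C@H](O[Si](C)(C)C(C)(C)C)[C@@H](OCc3ccc(OC)cc3)[C@@H]12 | intermediate
29 | C1,C3-diketone (hydrate of the ynone of 28) | C=C1C(=O)O[C@H]2/C=C(/C)C(=O)CC(=O)[C@](C)(O)[C@H](O[Si](C)(C)C(C)(C)C)[C@@H](OCc3ccc(OC)cc3)[C@@H]12 | intermediate (not isolated)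
30 | furanone (C3–O–C10 bridge, C1 ketone; C9 OTBS, C8 OPMB) | C=C1C(=O)O[C@H]2/C=C(/C)C3=CC(=O)[C@](C)(O3)[C@H](O[Si](C)(C)C(C)(C)C)[C@@H](OCc4ccc(OC)cc4)[C@@H]12 | intermediate
31 | C8 alcohol (C9 OTBS) | C=C1C(=O)O[C@H]2/C=C(/C)C3=CC(=O)[C@](C)(O3)[C@H](O[Si](C)(C)C(C)(C)C)[C@@H](O)[C@@H]12 | intermediate
32 | methacrylic anhydride | C=C(C)C(=O)OC(=O)C(C)=C | starting material
33 | C8 methacrylate, C9 OTBS | C=C1C(=O)O[C@H]2/C=C(/C)C3=CC(=O)[C@](C)(O3)[C@H](O[Si](C)(C)C(C)(C)C)[C@@H](OC(=O)C(C)=C)[C@@H]12 | intermediate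
34 | CNP0252578.4, (6S,7S,8S,9R,10R) | C=C(C)C(=O)O[C@H]1[C@H]2C(=C)C(=O)O[C@H]2/C=C(/C)C2=CC(=O)[C@](C)(O2)[C@@H]1O | target

Total step count: 25. Longest linear sequence: 25 steps (1 to 34); compounds 8, 10 and 32 enter as purchased materials.

Steps most likely to fail

Step 16 (key step). The risk is slow condensation of the sulfonyl hydrazide with the C2 carbonyl, which is flanked by the ketal carbon and the oxirane, so that acid-induced opening of the oxirane or loss of the ketal outruns hydrazone formation. The fallback is a Grob-type fragmentation that cleaves the same C1–C6 bond. Compound 19 is reduced at the oxirane C1–O bond with Na[PhSeB(OEt)3] to the β-hydroxy ketone F1. The tertiary C6 hydroxyl is capped with N-(trimethylsilyl)imidazole to give the silyl ether F2. KN(SiMe3)2 and PhNTf2 then convert the C2 ketone, which can enolise only toward C1, into the enol triflate F3. Bu4NF frees the C6 alkoxide, which fragments with loss of triflate (C1–C6 trans to the C2–O bond across C1=C2), and the route is rejoined at 21.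

Step 8. The risk is sluggish enamine addition to the hindered, ortho-brominated alkylidene malonate, with self-aldolisation of 10 and erosion of diastereo- and enantioselectivity. The fallback replaces amine catalysis by a chiral Lewis acid. Compound 9 is combined with the silyl ketene thioacetal F4 (from S-tert-butyl 2-[(4-methoxybenzyl)oxy]ethanethioate) in a Mukaiyama–Michael addition catalysed by [Cu(t-Bu-box)](SbF6)2, a bis(oxazoline) complex of divalent copper. Ketene acetal geometry and ligand antipode are chosen for the syn 7S,8S adduct, the thioester F5. A Fukuyama reduction (Et3SiH, Pd/C, acetone) of F5 rejoins the route at 11.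

Step 17. The risk is poor facial selectivity of hydride delivery to the medium-ring enone, which would give the C6 epimer. The fallback closes the lactone with inversion instead of retention. Compound 21 is reduced with a small hydride (NaBH4, CeCl3, MeOH) to the C6-epimeric hydroxy ester F6, which is saponified (LiOH, THF/H2O) to the hydroxy acid F7. A Mitsunobu lactonisation (PPh3, DIAD, THF) inverts the allylic C6 centre and rejoins the route at 23.

Further compounds
F1 | step 16 | β-hydroxy ketone (C6–OH, C1–H, C2 ketone, C3 ketal; C1 epimers) | COC1(OC)C(C)=C[C@@]2(O)C(C1=O)[C@]3(C)OC(C)(C)O[C@@H]3[C@@H](OCc3ccc(OC)cc3)[C@H]2CC(=O)OC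
F2 | step 16 | C6 trimethylsilyl ether of F1 | COC1(OC)C(C)=C[C@@]2(O[Si](C)(C)C)C(C1=O)[C@]3(C)OC(C)(C)O[C@@H]3[C@@H](OCc3ccc(OC)cc3)[C@H]2CC(=O)OC
F3 | step 16 | C1=C2 enol triflate of F2 | COC1(OC)C(C)=C[C@@]2(O[Si](C)(C)C)C(=C1OS(=O)(=O)C(F)(F)F)[C@]3(C)OC(C)(C)O[C@@H]3[C@@H](OCc3ccc(OC)cc3)[C@H]2CC(=O)OC
F4 | step 8 | (Z)-1-(tert-butylsulfanyl)-2-[(4-methoxybenzyl)oxy]-1-(trimethylsilyloxy)ethene | COc1ccc(CO/C=C(/O[Si](C)(C)C)SC(C)(C)C)cc1
F5 | step 8 | S-tert-butyl thioester analogue of 11 (C9 thioester; C7 S, C8 S) | COc1c(C)cc(c(Br)c1OCc1ccccc1)[C@@H]([C@H](OCc1ccc(OC)cc1)C(=O)SC(C)(C)C)C(C(=O)OC)C(=O)OC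
F6 | step 17 | C6-epimeric hydroxy ester (C6–OH trans to the C7 arm) | O[C@@H]1/C=C(/C)C(OC)(OC)C#C[C@]2(C)OC(C)(C)O[C@@H]2[C@@H](OCc2ccc(OC)cc2)[C@H]1CC(=O)OC
F7 | step 17 | C6-epimeric hydroxy acid | O[C@@H]1/C=C(/C)C(OC)(OC)C#C[C@]2(C)OC(C)(C)O[C@@H]2[C@@H](OCc2ccc(OC)cc2)[C@H]1CC(=O)O
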